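Two questions stand over these flasks, which differ in the other conformer charged.

| flask | starting material | other conformer | catalyst | added ligand | time |
|---|---|---|---|---|---|
| Tuesday's | 1.0 M | 0.0300 equiv | 0.2 mol% | 1.5 mM | 40 s |
| Sunday's | 1.0 M | 0.0800 equiv | 0.2 mol% | 1.5 mM | 40 s |
| Saturday's | 1.0 M | 0.250 equiv | 0.2 mol% | 1.5 mM | 40 s |
| Wednesday's | 1.0 M | 0.800 equiv | 0.2 mol% | 1.5 mM | 40 s |
| Monday's | 1.0 M | 2.50 equiv | 0.2 mol% | 1.5 mM | 40 s |

    catalyst + other conformer → catalyst + isomer of the product (k1 = 92 M⁻¹ s⁻¹)
    starting material + catalyst → catalyst + target (k2 = 88 M⁻¹ s⁻¹)
    starting material ⇌ other conformer (K3 = 0.0038, k3 = 0.54 s⁻¹)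
    catalyst + added ligand ⇌ idle complex, settled at all times (K4 = 1400 M⁻¹)

1. [target] at the end for Tuesday's, Sunday's, Saturday's, Wednesday's, Monday's, in this order
2. how the row runs (rises all the way / hardly changes / rises, then falls / falls all the way / falls, then rises)

- "hardly changes" means that all values lie within two and a half points (for a concentration: within two and a half percent of the largest)
- run time (Tuesday's): 40 s

- I count turnovers. The catalyst comes back from both catalysed steps, and the ligand enters neither of them, so I take the split between free catalyst and idle complex as constant through the run. Out of 2.00 mM charged, with a binding constant times charged catalyst of 2.8, the balance gives 0.907 mM idle complex and 1.09 mM free catalyst.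
- Other conformer returns to starting material with a constant of 142 s⁻¹, while the pool of both conformers is used with 0.0962 s⁻¹. Because the return is much faster than that use, added other conformer joins the starting material within about 7.01 ms, and I treat the two as one pool, decaying pseudo-first-order.
- In Tuesday's flask, a free catalyst at the starting rate makes 3630 turnovers in the run, and the pool offers 942 molecules per free catalyst. Their ratio, 3.85, is the reach: the rate constant of the target step times free catalyst times run time. The pool cancels from it, so with catalyst and ligand held as in these recipes I reckon the fraction of pool left after the run as exp(−reach), for each listed charge of other conformer.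
- Drawn as a fraction of the pool, the target curve starts with a slope of 0.0962 s⁻¹; the pool has a half-life of 7.21 s, and the curve bends over near 23.9 s, where a tenth of the pool remains.
- The curve runs towards a level under the whole pool. Other conformer stands at 0.0038 of starting material in the pool, so I reckon isomer of the product to form at 0.397% of the rate of target, which leaves a level of 99.6%.
- At the end of the run I expect 97.5% of the pool as target. That is 1.00 M in Tuesday's flask and 3.41 M in Monday's, so I commit to a row that climbs with the charge.
- The forecast reads 1.004 M, 1.053 M, 1.218 M, 1.754 M, 3.41 M, and its shape is: rises all the way. Its ground is that “The conformers equilibrate within milliseconds, far faster than catalysis”.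
- The simulation gives 1.00 M, 1.05 M, 1.22 M, 1.75 M, 3.41 M, and its shape is: rises all the way.
- At 6.99 s in Tuesday's flask, starting material has a half-life of 7.2 s by the catalysed step against 1.3 s by the forward passage to other conformer, a rate ratio of 0.18. The reach of 3.85 leaves 2.13% of the pool, and starting material at 40.0 s stands at 2.13% of the two conformers together charged in Tuesday's flask and at 2.12% in Monday's, whose pool is 3.40 times as large.

All constants were set for the occasion, and the outcome is calculated.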